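**Retrosynthetic overview**
1. 14 ⇐ lactone 13 (C2=O → C2=CH2) ⇐ acyclic prenyl hydroxy amide 11 by 6-endo bromo-cyclisation; ring B (the oxane) is closed last and C5 is set there.
2. 11 ⇐ keto amide 9 by catalyst-controlled allylboration (sets C3) and cross-metathesis; 9 ⇐ its C1′ epimer 7 through a silyl enol ether that is protonated anti to the axial C3′–Br.
3. 7 ⇐ bridged bromolactone 4 by chloride opening through the bromonium ion (Br/Cl trans) and one-carbon homologation with t-BuNC.
4. 4 ⇐ isoprene 1 + acrylic acid 2 by an asymmetric Diels–Alder reaction and bromolactonization in one flask; ring A and the bridging lactone (a temporary stereochemical tether) are formed together, first.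

Assumption: the named enantiomer of the chiral catalyst in step 4 gives the configuration drawn; if the observed sense is opposite, the mirror-image catalyst is used.
Locants: ring A = C1′–C6′ (side chain on C1′, Br on C3′, Cl/Me on C4′); ring B = O1–C6.

**Step 1**
Reactants: 1 isoprene (2-methylbuta-1,3-diene); 2 acrylic acid (prop-2-enoic acid)
Product: 4 (1S,4R,6S)-6-bromo-1-methyl-2-oxabicyclo[2.2.2]octan-3-one, via cyclohexene acid 3 (not isolated)
Conditions: 3,3-diphenyl-1-(o-tolyl)tetrahydro-1H,3H-pyrrolo[1,2-c][1,3,2]oxazaborole·HNTf2 (10 mol %, using the enantiomer that gives (1R)-3), CH2Cl2, −40 → −20 °C; strip excess 1; then NBS, MeCN, 0 °C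
Reagents that add atoms: N-bromosuccinimide (O=C1CCC(=O)N1Br)
Why: A cationic-oxazaborolidine-catalysed Diels–Alder reaction gives the para adduct and sets C1′ (R), and bromolactonization in the same flask lets the cis carboxylate attack the tertiary alkene carbon so that Br is forced anti to it, which forms the carbocycle and the bridging lactone in one operation and fixes C3′ and C4′ relative to C1′.

**Step 2**
Reactants: 4 (1S,4R,6S)-6-bromo-1-methyl-2-oxabicyclo[2.2.2]octan-3-one
Product: 7 2-[(1R,3S,4S)-3-bromo-4-chloro-4-methylcyclohexyl]-N-tert-butyl-2-oxoacetamide, via acid chloride 5 (not isolated), via imidoyl chloride 6 (not isolated)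
Conditions: SOCl2, ZnCl2 (cat.), 65 °C; evaporate; then t-BuNC, CH2Cl2, 25 °C; then NaHCO3, H2O/THF, 0 °C
Reagents that add atoms: thionyl chloride (O=S(Cl)Cl); tert-butyl isocyanide ([C-]#[N+]C(C)(C)C); water (O)
Why: Proposed new method: the closest known reaction type is the ZnCl2-catalysed SOCl2 cleavage of lactones to ω-chloroacyl chlorides; here the tertiary C4′–O bond ionises with anchimeric assistance from the anti-periplanar C3′–Br, chloride reopens the bromonium ion at the tertiary carbon anti to bromine (net retention at C4′, Br and Cl trans-diaxial), and the Nef isocyanide reaction of the acid chloride followed by hydrolysis of the imidoyl chloride supplies C2 as a carboxamide.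

**Step 3**
Reactants: 7 2-[(1R,3S,4S)-3-bromo-4-chloro-4-methylcyclohexyl]-N-tert-butyl-2-oxoacetamide
Product: 8 trimethylsilyl 2-[(3S,4S)-3-bromo-4-chloro-4-methylcyclohexylidene]-N-tert-butyl-2-(trimethylsilyloxy)ethanimidate (E/Z mixture, used crude)
Conditions: TMSOTf (2.4 equiv), Et3N, CH2Cl2, 0 °C; pentane, filter
Reagents that add atoms: trimethylsilyl trifluoromethanesulfonate (C[Si](C)(C)OS(=O)(=O)C(F)(F)F)
Why: Soft enolisation and silylation give the silyl enol ether (and O-silyl imidate), which deliberately erases C1′, so far trans to Br (the wrong relationship), while C3′ and C4′ are untouched.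

**Step 4**
Reactants: 8 trimethylsilyl 2-[(3S,4S)-3-bromo-4-chloro-4-methylcyclohexylidene]-N-tert-butyl-2-(trimethylsilyloxy)ethanimidate
Product: 10 (2S)-2-[(1S,3S,4S)-3-bromo-4-chloro-4-methylcyclohexyl]-N-tert-butyl-2-hydroxypent-4-enamide, via keto amide 9 (not isolated)
Conditions: HCl (2.0 equiv, Et2O), CH2Cl2, −95 °C; then allyl-B(OiPr)2, (S)-3,3′-dibromo-1,1′-bi-2-naphthol (15 mol %), toluene, −78 → −40 °C; aq. NaHCO3
Reagents that add atoms: allyl(diisopropoxy)borane (C=CCB(OC(C)C)OC(C)C)
Why: Proposed new method: the closest known reaction types are kinetic protonation of exocyclic cyclohexylidene enol derivatives from the less hindered face (Zimmerman type) and chiral-diol-catalysed asymmetric allylboration of ketones (Schaus type); here HCl protonates the silyl enol ether anti to the axial C3′–Br (1,3-diaxial shielding in the conformer with Br and Cl axial), giving the less stable C1′ epimer with the side chain cis to Br, and the ketone is trapped at once by allylboration on its Re face, which sets C3 as S under catalyst control because C1′ exerts little local bias.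

**Step 5**
Reactants: 10 (2S)-2-[(1S,3S,4S)-3-bromo-4-chloro-4-methylcyclohexyl]-N-tert-butyl-2-hydroxypent-4-enamide
Product: 11 (2S)-2-[(1S,3S,4S)-3-bromo-4-chloro-4-methylcyclohexyl]-N-tert-butyl-2-hydroxy-5-methylhex-4-enamide
Conditions: 2-methylbut-2-ene (excess), second-generation Grubbs catalyst (5 mol %), CH2Cl2, 40 °C
Reagents that add atoms: 2-methylbut-2-ene (CC=C(C)C)
Why: Olefin cross-metathesis turns the allyl group into a prenyl group without touching any stereocentre, alkyl halide, hydroxyl or amide.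

**Step 6**
Reactants: 11 (2S)-2-[(1S,3S,4S)-3-bromo-4-chloro-4-methylcyclohexyl]-N-tert-butyl-2-hydroxy-5-methylhex-4-enamide
Product: 13 (3S,5R)-5-bromo-3-[(1S,3S,4S)-3-bromo-4-chloro-4-methylcyclohexyl]-3-hydroxy-6,6-dimethyloxan-2-one, via imino lactone 12 (not isolated)
Conditions: NBS, MeCN, −20 °C; then aq. AcOH, 25 °C
Reagents that add atoms: N-bromosuccinimide (O=C1CCC(=O)N1Br); water (O)
Why: 6-endo bromo-cyclisation (halolactonization through the amide oxygen, Markovnikov attack at the tertiary carbon) runs through a chair transition state with the cyclohexyl group equatorial and Br anti to the incoming oxygen, which sets C5 as R (Br cis to cyclohexyl, OH axial), and the imino lactone is then hydrolysed to the lactone.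

**Step 7**
Reactants: 13 (3S,5R)-5-bromo-3-[(1S,3S,4S)-3-bromo-4-chloro-4-methylcyclohexyl]-3-hydroxy-6,6-dimethyloxan-2-one
Product: 14 (3S,5R)-5-bromo-3-[(1S,3S,4S)-3-bromo-4-chloro-4-methylcyclohexyl]-6,6-dimethyl-2-methylideneoxan-3-ol
Conditions: Cp2Ti(CH2)(Cl)AlMe2 (Tebbe reagent, 3 equiv), pyridine, THF–toluene, −40 → 0 °C; aq. NaOH
Reagents that add atoms: Tebbe reagent (C[Al](C)C[Ti](Cl)(C1C=CC=C1)C1C=CC=C1)
Why: Tebbe methylenation of the lactone carbonyl gives the enol ether, which can only be exocyclic because C3 is quaternary, under non-acidic conditions that leave the halides and all stereocentres intact; the excess reagent covers the free tertiary hydroxyl, which is held as a titanium alkoxide and released on basic work-up.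

**Compound list**
1 | 2-methylbuta-1,3-diene (isoprene) | C=CC(C)=C | starting material
2 | prop-2-enoic acid (acrylic acid) | C=CC(=O)O | starting material
3 | (1R)-4-methylcyclohex-3-ene-1-carboxylic acid | OC(=O)[C@@H]1CCC(C)=CC1 | intermediate
4 | (1S,4R,6S)-6-bromo-1-methyl-2-oxabicyclo[2.2.2]octan-3-one | O=C3[C@@H]1CC[C@](C)(O3)[C@@H](Br)C1 | intermediate
5 | (1R,3S,4S)-3-bromo-4-chloro-4-methylcyclohexane-1-carbonyl chloride | ClC(=O)[C@@H]1CC[C@](C)(Cl)[C@@H](Br)C1 | intermediate
6 | N-tert-butyl-2-[(1R,3S,4S)-3-bromo-4-chloro-4-methylcyclohexyl]-2-oxoethanimidoyl chloride | CC(C)(C)N=C(Cl)C(=O)[C@@H]1CC[C@](C)(Cl)[C@@H](Br)C1 | intermediate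
7 | 2-[(1R,3S,4S)-3-bromo-4-chloro-4-methylcyclohexyl]-N-tert-butyl-2-oxoacetamide | CC(C)(C)NC(=O)C(=O)[C@@H]1CC[C@](C)(Cl)[C@@H](Br)C1 | intermediate
8 | trimethylsilyl 2-[(3S,4S)-3-bromo-4-chloro-4-methylcyclohexylidene]-N-tert-butyl-2-(trimethylsilyloxy)ethanimidate | CC(C)(C)N=C(O[Si](C)(C)C)C(O[Si](C)(C)C)=C1CC[C@](C)(Cl)[C@@H](Br)C1 | intermediate
9 | 2-[(1S,3S,4S)-3-bromo-4-chloro-4-methylcyclohexyl]-N-tert-butyl-2-oxoacetamide | CC(C)(C)NC(=O)C(=O)[C@H]1CC[C@](C)(Cl)[C@@H](Br)C1 | intermediate
10 | (2S)-2-[(1S,3S,4S)-3-bromo-4-chloro-4-methylcyclohexyl]-N-tert-butyl-2-hydroxypent-4-enamide | C=CC[C@@](O)(C(=O)NC(C)(C)C)[C@H]1CC[C@](C)(Cl)[C@@H](Br)C1 | intermediate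
11 | (2S)-2-[(1S,3S,4S)-3-bromo-4-chloro-4-methylcyclohexyl]-N-tert-butyl-2-hydroxy-5-methylhex-4-enamide | CC(C)=CC[C@@](O)(C(=O)NC(C)(C)C)[C@H]1CC[C@](C)(Cl)[C@@H](Br)C1 | intermediate
12 | (3S,5R)-5-bromo-3-[(1S,3S,4S)-3-bromo-4-chloro-4-methylcyclohexyl]-2-(tert-butylimino)-6,6-dimethyloxan-3-ol | CC(C)(C)N=C1OC(C)(C)[C@H](Br)C[C@]1(O)[C@H]1CC[C@](C)(Cl)[C@@H](Br)C1 | intermediate
13 | (3S,5R)-5-bromo-3-[(1S,3S,4S)-3-bromo-4-chloro-4-methylcyclohexyl]-3-hydroxy-6,6-dimethyloxan-2-one | O=C1OC(C)(C)[C@H](Br)C[C@]1(O)[C@H]1CC[C@](C)(Cl)[C@@H](Br)C1 | intermediate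
14 | (3S,5R)-5-bromo-3-[(1S,3S,4S)-3-bromo-4-chloro-4-methylcyclohexyl]-6,6-dimethyl-2-methylideneoxan-3-ol | C=C1OC(C)(C)[C@H](Br)C[C@]1(O)[C@H]1CC[C@](C)(Cl)[C@@H](Br)C1 | target

**Total step count:** 7. **Longest linear sequence:** 7.

**Steps most likely to fail, with fallbacks**

Risk at step 2 (opening of a tertiary bromolactone without elimination or halogen scrambling). If it fails, the lactone tether is abandoned. The fallback sets out from 3, isolated after the Diels–Alder stage. Oxalyl chloride gives (1R)-4-methylcyclohex-3-ene-1-carbonyl chloride F1. BrCl (from NBS and Me3SiCl, CH2Cl2, −78 °C) then adds trans-diaxially: the bromonium ion forms on the face anti to the equatorial COCl group and chloride enters at the tertiary carbon. This comes back to the route at 5; the minor face isomer is removed by chromatography at 7, before any base is used.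

Risk at step 4 (face-selective protonation, configurational stability of 9, and enantioface control on an α-keto amide). If 9 re-epimerises or the protonation is unselective, C1′ is set on an ester, where C-protonation is irreversible. The fallback sets out from 5. Methanol/pyridine gives methyl (1R,3S,4S)-3-bromo-4-chloro-4-methylcyclohexane-1-carboxylate F2. LiN(iPr)2 (THF, −78 °C) followed by a 2,6-di-tert-butylphenol quench protonates the enolate anti to the axial bromine and gives methyl (1S,3S,4S)-3-bromo-4-chloro-4-methylcyclohexane-1-carboxylate F3. LiOH (THF/H2O, 0 °C) gives (1S,3S,4S)-3-bromo-4-chloro-4-methylcyclohexane-1-carboxylic acid F4, and oxalyl chloride gives (1S,3S,4S)-3-bromo-4-chloro-4-methylcyclohexane-1-carbonyl chloride F5. t-BuNC gives N-tert-butyl-2-[(1S,3S,4S)-3-bromo-4-chloro-4-methylcyclohexyl]-2-oxoethanimidoyl chloride F6. Cold buffered hydrolysis of F6 comes back to the route at 9, which is allylborated at once as in step 4.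

Risk at step 7 (methylenation of a hindered α-hydroxy lactone carrying three carbon–halogen bonds). If the Tebbe reaction fails, the exocyclic carbon is added as a nucleophile instead. The fallback sets out from 13. MeLi (2.2 equiv, THF, −78 °C) gives the lactol (3S,5R)-5-bromo-3-[(1S,3S,4S)-3-bromo-4-chloro-4-methylcyclohexyl]-2,6,6-trimethyloxane-2,3-diol F7. Dehydration of the hemiketal hydroxyl (MsCl, Et3N, 0 °C) can only eliminate towards the methyl group and comes back to the route at 14.

**Further compounds**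
F1 | step 2 | (1R)-4-methylcyclohex-3-ene-1-carbonyl chloride | ClC(=O)[C@@H]1CCC(C)=CC1
F2 | step 4 | methyl (1R,3S,4S)-3-bromo-4-chloro-4-methylcyclohexane-1-carboxylate | COC(=O)[C@@H]1CC[C@](C)(Cl)[C@@H](Br)C1
F3 | step 4 | methyl (1S,3S,4S)-3-bromo-4-chloro-4-methylcyclohexane-1-carboxylate | COC(=O)[C@H]1CC[C@](C)(Cl)[C@@H](Br)C1
F4 | step 4 | (1S,3S,4S)-3-bromo-4-chloro-4-methylcyclohexane-1-carboxylic acid | OC(=O)[C@H]1CC[C@](C)(Cl)[C@@H](Br)C1
F5 | step 4 | (1S,3S,4S)-3-bromo-4-chloro-4-methylcyclohexane-1-carbonyl chloride | ClC(=O)[C@H]1CC[C@](C)(Cl)[C@@H](Br)C1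
F6 | step 4 | N-tert-butyl-2-[(1S,3S,4S)-3-bromo-4-chloro-4-methylcyclohexyl]-2-oxoethanimidoyl chloride | CC(C)(C)N=C(Cl)C(=O)[C@H]1CC[C@](C)(Cl)[C@@H](Br)C1
F7 | step 7 | (3S,5R)-5-bromo-3-[(1S,3S,4S)-3-bromo-4-chloro-4-methylcyclohexyl]-2,6,6-trimethyloxane-2,3-diol | CC1(O)OC(C)(C)[C@H](Br)C[C@]1(O)[C@H]1CC[C@](C)(Cl)[C@@H](Br)C1
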